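**Plan**

- Numbering used throughout: C1 = oxirane carbon bearing CH2OBz (C7), C2 = CHOH, C3 = CHOBz, C4=C5 = ring alkene, C6 = oxirane CH.
- Retrosynthesis: the oxirane is taken back to a C1=C6 alkene (epoxidation directed by the cis C2 hydroxyl), the benzoates are removed, and the cyclohexadiene is then cut at C1–C2 and at C4=C5.
- The feature that allows this: in the six-membered ring the C4=C5 double bond lies opposite the C1–C2 bond, so the ring divides into two three-carbon units. C2–C3–C4 is an α-oxy β,γ-unsaturated aldehyde (electrophile at C2, vinyl at C4); C5–C6–C1 is a 2-metallated 1,3-diene (nucleophile at C1, vinyl at C5).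
- Forward: iododiene 5 (from but-2-yne-1,4-diol) and aldehyde 9 (from (S)-but-3-ene-1,2-diol) are joined in one flask. Alkenyllithium addition forms C1–C2, then ring-closing metathesis forms C4=C5 and the carbocycle. Desilylation, dibenzoylation at O7 and O3, and epoxidation of C1=C6 follow.
- Stereochemistry: C3 from the chiral pool; C2 by Felkin–Anh 1,2-induction (anti adduct = cis-diol of the ring); C1 and C6 by oxygen delivery from the face of the C2 hydroxyl. Helpers are the two TBS ethers and the C1=C6 alkene (oxidation level of the oxirane); both are taken out after the key step.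

Key step: step 8

Remark: the target is read as (1S,2S,3S,6R), i.e. oxirane oxygen, C2–OH and C3–OBz all on one face of the ring and the CH2OBz group on the other.

**Route**

Step 1
Reactants: 1 but-2-yne-1,4-diol
Product: 2 4-[(tert-butyldimethylsilyl)oxy]but-2-yn-1-ol
Conditions: NaH (1.0 equiv), THF, 0 °C; TBSCl (1.0 equiv), rt
Reagents that add atoms: tert-butyldimethylsilyl chloride, CC(C)(C)[Si](C)(C)Cl
Why: Monosilylation of a symmetric diol through its sparingly soluble monosodium alkoxide (Williamson-type O-silylation), which should react once with one equivalent of TBSCl; no stereocentre is involved.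

Step 2
Reactants: 2 4-[(tert-butyldimethylsilyl)oxy]but-2-yn-1-ol
Product: 3 (2Z)-4-[(tert-butyldimethylsilyl)oxy]-3-iodobut-2-en-1-ol
Conditions: NaAlH2(OCH2CH2OMe)2 (Red-Al), THF, 0 °C to rt; then I2, THF, −78 to 0 °C
Reagents that add atoms: iodine, II
Why: Hydroxyl-directed trans-hydroalumination of the propargylic alcohol places aluminium on the distal alkyne carbon, and iodinolysis with retention should give the (Z)-vinyl iodide, which fixes the cis relation of C2 and C5 across the later C1=C6 bond.

Step 3
Reactants: 3 (2Z)-4-[(tert-butyldimethylsilyl)oxy]-3-iodobut-2-en-1-ol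
Product: 4 (2Z)-4-[(tert-butyldimethylsilyl)oxy]-3-iodobut-2-enal
Conditions: MnO2 (activated, excess), CH2Cl2, rt, dark
Reagents that add atoms: none
Why: Neutral MnO2 oxidation of the primary allylic alcohol stops at the enal and should leave the (Z)-iodoalkene geometry and the silyl ether intact.

Step 4
Reactants: 4 (2Z)-4-[(tert-butyldimethylsilyl)oxy]-3-iodobut-2-enal
Product: 5 tert-butyl{[(2Z)-2-iodopenta-2,4-dien-1-yl]oxy}dimethylsilane
Conditions: Ph3PCH3Br, KN(SiMe3)2, THF, 0 °C; then 4, −78 to 0 °C
Reagents that add atoms: methyltriphenylphosphonium bromide, C[P+](c1ccccc1)(c1ccccc1)c1ccccc1.[Br-]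
Why: Wittig methylenation by the non-stabilized ylide should add 1,2 to the aldehyde faster than it attacks the vinylic iodide, and builds the vinyl group that carries C5.

Step 5
Reactants: 6 (2S)-but-3-ene-1,2-diol
Product: 7 (3S)-3,4-bis[(tert-butyldimethylsilyl)oxy]but-1-ene
Conditions: TBSCl (2.4 equiv), imidazole, DMF, rt
Reagents that add atoms: tert-butyldimethylsilyl chloride, CC(C)(C)[Si](C)(C)Cl
Why: Standard silylation (TBSCl, imidazole) of both hydroxyls leaves the stereocentre untouched.

Step 6
Reactants: 7 (3S)-3,4-bis[(tert-butyldimethylsilyl)oxy]but-1-ene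
Product: 8 (2S)-2-[(tert-butyldimethylsilyl)oxy]but-3-en-1-ol
Conditions: HF·pyridine, pyridine, THF, 0 °C
Reagents that add atoms: none
Why: Buffered HF·pyridine should cleave the less hindered primary silyl ether selectively (chemoselective desilylation).

Step 7
Reactants: 8 (2S)-2-[(tert-butyldimethylsilyl)oxy]but-3-en-1-ol
Product: 9 (2S)-2-[(tert-butyldimethylsilyl)oxy]but-3-enal
Conditions: Dess–Martin periodinane, pyridine, CH2Cl2, 0 °C; used at once
Reagents that add atoms: none
Why: Dess–Martin oxidation under buffered, non-basic conditions should give the aldehyde without epimerization of the α-stereocentre, provided it is used at once.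

Step 8
Reactants: 5 tert-butyl{[(2Z)-2-iodopenta-2,4-dien-1-yl]oxy}dimethylsilane; 9 (2S)-2-[(tert-butyldimethylsilyl)oxy]but-3-enal
Product: 13 (1R,6S)-6-[(tert-butyldimethylsilyl)oxy]-2-{[(tert-butyldimethylsilyl)oxy]methyl}cyclohexa-2,4-dien-1-ol, via alkenyllithium 10 (not isolated), via lithium alkoxide 11 (not isolated), via triene alcohol 12 (not isolated)
Conditions: 5, t-BuLi (2.1 equiv), Et2O, −78 °C; 9, −78 °C; AcOH (1.1 equiv); then CH2Cl2 (dilution), second-generation Hoveyda–Grubbs catalyst RuCl2(=CH-C6H4-2-OiPr)(H2IMes) (5 mol %), 40 °C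
Reagents that add atoms: none
Why: Iodine–lithium exchange on 5 gives alkenyllithium 10 with retention of the double-bond geometry, its 1,2-addition to aldehyde 9 forms C1–C2 (alkoxide 11, protonated in the flask to triene alcohol 12), and the ruthenium alkylidene then joins the terminal vinyl carbons C4 and C5 by ring-closing metathesis with loss of ethylene, so that one operation unites a C5–C6–C1 unit and a C2–C3–C4 unit into the complete carbocycle. The closest known reaction types are the Felkin–Anh addition of an alkenyl metal to an α-silyloxy aldehyde and the diene–ene ring-closing metathesis that gives cyclohexa-1,3-dienes, here run in sequence without isolation. The six-membered ring closes by metathesis between the monosubstituted alkene on C3 and the terminal alkene of the 1,3-diene; the C1=C6 bond already holds C2 and C5 cis, so only the ring (Z) alkene can result. The one new stereocentre, C2, is controlled by 1,2-induction from C3: with the bulky, non-chelating OTBS group anti to the incoming nucleophile (polar Felkin–Anh model) the 2,3-anti adduct should form, which is the cis-diol relation of the ring; C3 comes unchanged from 6. The step needs carbonyl addition to outrun deprotonation of the acidic C3–H of 9, which −78 °C in ether should secure, and needs the catalyst to survive the lithium salts, which neutralization with AcOH before its addition should secure.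

Step 9
Reactants: 13 (1R,6S)-6-[(tert-butyldimethylsilyl)oxy]-2-{[(tert-butyldimethylsilyl)oxy]methyl}cyclohexa-2,4-dien-1-ol
Product: 14 (1S,2R)-3-(hydroxymethyl)cyclohexa-3,5-diene-1,2-diol
Conditions: Bu4NF (2.5 equiv), THF, 0 °C to rt
Reagents that add atoms: none
Why: Fluoride-induced desilylation removes both TBS helpers under non-acidic conditions, which the acid-labile cis-dihydrodiol should tolerate.

Step 10
Reactants: 14 (1S,2R)-3-(hydroxymethyl)cyclohexa-3,5-diene-1,2-diol
Product: 15 [(5S,6R)-5-(benzoyloxy)-6-hydroxycyclohexa-1,3-dien-1-yl]methyl benzoate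
Conditions: BzCl (2.05 equiv), pyridine, CH2Cl2, −40 to −20 °C
Reagents that add atoms: benzoyl chloride, O=C(Cl)c1ccccc1
Why: Sterically controlled acylation (benzoyl chloride/pyridine) should take the primary allylic hydroxyl and then the C3 hydroxyl, which lies distal to the ring substituent, before the C2 hydroxyl that is flanked by the substituted C1.

Step 11
Reactants: 15 [(5S,6R)-5-(benzoyloxy)-6-hydroxycyclohexa-1,3-dien-1-yl]methyl benzoate
Product: 16 [(1S,2S,3S,6R)-3-(benzoyloxy)-2-hydroxy-7-oxabicyclo[4.1.0]hept-4-en-1-yl]methyl benzoate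
Conditions: VO(acac)2 (5 mol %), t-BuOOH (1.5 equiv), CH2Cl2, 0 °C to rt
Reagents that add atoms: tert-butyl hydroperoxide, CC(C)(C)OO
Why: Hydroxyl-directed, vanadium-catalysed epoxidation should deliver oxygen to the allylic C1=C6 bond from the face of the C2 hydroxyl, which sets C1 and C6 cis to both ring oxygens, while the C4=C5 bond, only homoallylic and deactivated by the allylic benzoate, should be spared.

**Compound list**

1 | but-2-yne-1,4-diol | OCC#CCO | starting material
2 | 4-[(tert-butyldimethylsilyl)oxy]but-2-yn-1-ol | CC(C)(C)[Si](C)(C)OCC#CCO | intermediate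
3 | (2Z)-4-[(tert-butyldimethylsilyl)oxy]-3-iodobut-2-en-1-ol (iodine cis to CH2OH) | OC/C=C(\I)CO[Si](C)(C)C(C)(C)C | intermediate
4 | (2Z)-4-[(tert-butyldimethylsilyl)oxy]-3-iodobut-2-enal | O=C/C=C(\I)CO[Si](C)(C)C(C)(C)C | intermediate
5 | tert-butyl{[(2Z)-2-iodopenta-2,4-dien-1-yl]oxy}dimethylsilane (iodine cis to the vinyl group) | C=C/C=C(\I)CO[Si](C)(C)C(C)(C)C | intermediate
6 | (2S)-but-3-ene-1,2-diol | C=C[C@H](O)CO | starting material
7 | (3S)-3,4-bis[(tert-butyldimethylsilyl)oxy]but-1-ene | C=C[C@H](O[Si](C)(C)C(C)(C)C)CO[Si](C)(C)C(C)(C)C | intermediate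
8 | (2S)-2-[(tert-butyldimethylsilyl)oxy]but-3-en-1-ol | C=C[C@H](O[Si](C)(C)C(C)(C)C)CO | intermediate
9 | (2S)-2-[(tert-butyldimethylsilyl)oxy]but-3-enal | C=C[C@H](O[Si](C)(C)C(C)(C)C)C=O | intermediate
10 | [(2E)-1-[(tert-butyldimethylsilyl)oxy]penta-2,4-dien-2-yl]lithium (lithium in place of the iodine of 5, cis to the vinyl group; not isolated) | C=C/C=C(\[Li])CO[Si](C)(C)C(C)(C)C | intermediate
11 | lithium (3S,4R,5Z)-3-[(tert-butyldimethylsilyl)oxy]-5-{[(tert-butyldimethylsilyl)oxy]methyl}octa-1,5,7-trien-4-olate (not isolated) | C=C/C=C(/CO[Si](C)(C)C(C)(C)C)\[C@@H]([O-])[C@@H](O[Si](C)(C)C(C)(C)C)C=C.[Li+] | intermediate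
12 | (3S,4R,5Z)-3-[(tert-butyldimethylsilyl)oxy]-5-{[(tert-butyldimethylsilyl)oxy]methyl}octa-1,5,7-trien-4-ol (not isolated) | C=C/C=C(/CO[Si](C)(C)C(C)(C)C)\[C@@H](O)[C@@H](O[Si](C)(C)C(C)(C)C)C=C | intermediate
13 | (1R,6S)-6-[(tert-butyldimethylsilyl)oxy]-2-{[(tert-butyldimethylsilyl)oxy]methyl}cyclohexa-2,4-dien-1-ol (OH and OTBS cis) | CC(C)(C)[Si](C)(C)OCC1=CC=C[C@H](O[Si](C)(C)C(C)(C)C)[C@@H]1O | intermediate
14 | (1S,2R)-3-(hydroxymethyl)cyclohexa-3,5-diene-1,2-diol (cis-diol) | OCC1=CC=C[C@H](O)[C@@H]1O | intermediate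
15 | [(5S,6R)-5-(benzoyloxy)-6-hydroxycyclohexa-1,3-dien-1-yl]methyl benzoate | O=C(OCC1=CC=C[C@H](OC(=O)c2ccccc2)[C@@H]1O)c1ccccc1 | intermediate
16 | [(1S,2S,3S,6R)-3-(benzoyloxy)-2-hydroxy-7-oxabicyclo[4.1.0]hept-4-en-1-yl]methyl benzoate | O=C(OC[C@@]12O[C@@H]1C=C[C@H](OC(=O)c1ccccc1)[C@@H]2O)c1ccccc1 | target

**Step count and risks**

Total step count: 11. Longest linear sequence: 8 steps (steps 1–4, then 8–11).

Steps most likely to fail:

Step 8. The basic alkenyllithium may deprotonate the aldehyde at C3 instead of adding, the facial selectivity at C2 may be poor, and the salts of the first stage may deactivate the ruthenium carbene. The fallback sets out from 5 and 9 and separates the two bond formations. A Nozaki–Hiyama–Kishi coupling (CrCl2, NiCl2 (cat.), DMSO, rt) joins them through a non-basic organochromium species and should give triene alcohol 12, which is now isolated and freed of its C2 epimer by chromatography. Ring-closing metathesis as a separate operation (second-generation Grubbs catalyst RuCl2(=CHPh)(H2IMes)(PCy3), CH2Cl2, 40 °C, high dilution) then comes back to the route at 13. No compound outside the compound list arises (F0).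

Step 10. Discrimination between the C3 and C2 hydroxyls may be insufficient, with over-acylation or acyl migration between the cis oxygens. The fallback sets out from 13 and moves the epoxidation ahead of the acylation. Hydroxyl-directed epoxidation (VO(acac)2, t-BuOOH, CH2Cl2) should give (1S,2S,3S,6R)-3-[(tert-butyldimethylsilyl)oxy]-1-{[(tert-butyldimethylsilyl)oxy]methyl}-7-oxabicyclo[4.1.0]hept-4-en-2-ol F1. Desilylation (Bu4NF buffered with AcOH, THF, 0 °C) should give (1S,2S,3S,6R)-1-(hydroxymethyl)-7-oxabicyclo[4.1.0]hept-4-ene-2,3-diol F2. In F2 the C2 hydroxyl is flanked by the fully substituted oxirane carbon, so benzoylation (BzCl 2.05 equiv, pyridine, CH2Cl2, −40 °C) should take O7 and O3 only; the detour comes back to the route at 16.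

Step 7. The aldehyde may epimerize at its α-carbon, and its double bond may move into conjugation, during oxidation or before use. The fallback sets out from 8 and avoids the free aldehyde. Oxidation (TEMPO (cat.), PhI(OAc)2, MeCN–H2O) should give (2S)-2-[(tert-butyldimethylsilyl)oxy]but-3-enoic acid F3. Amidation (MeNH(OMe)·HCl, EDC·HCl, i-Pr2NEt, CH2Cl2) should give the Weinreb amide (2S)-2-[(tert-butyldimethylsilyl)oxy]-N-methoxy-N-methylbut-3-enamide F4. Acylation of alkenyllithium 10 (from 5, t-BuLi, Et2O, −78 °C) should give (3S,5Z)-3-[(tert-butyldimethylsilyl)oxy]-5-{[(tert-butyldimethylsilyl)oxy]methyl}octa-1,5,7-trien-4-one F5. Reagent-controlled Corey–Bakshi–Shibata reduction ((R)-2-methyl-CBS-oxazaborolidine, catecholborane, toluene, −78 °C) should set C2 and come back to the route at 12, which is isolated and closed to 13 by the metathesis stage of step 8 run on its own.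

Further compounds
F0 | step 8 | none | none
F1 | step 10 | (1S,2S,3S,6R)-3-[(tert-butyldimethylsilyl)oxy]-1-{[(tert-butyldimethylsilyl)oxy]methyl}-7-oxabicyclo[4.1.0]hept-4-en-2-ol | CC(C)(C)[Si](C)(C)OC[C@@]12O[C@@H]1C=C[C@H](O[Si](C)(C)C(C)(C)C)[C@@H]2O
F2 | step 10 | (1S,2S,3S,6R)-1-(hydroxymethyl)-7-oxabicyclo[4.1.0]hept-4-ene-2,3-diol | OC[C@@]12O[C@@H]1C=C[C@H](O)[C@@H]2O
F3 | step 7 | (2S)-2-[(tert-butyldimethylsilyl)oxy]but-3-enoic acid | C=C[C@H](O[Si](C)(C)C(C)(C)C)C(=O)O
F4 | step 7 | (2S)-2-[(tert-butyldimethylsilyl)oxy]-N-methoxy-N-methylbut-3-enamide | C=C[C@H](O[Si](C)(C)C(C)(C)C)C(=O)N(C)OC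
F5 | step 7 | (3S,5Z)-3-[(tert-butyldimethylsilyl)oxy]-5-{[(tert-butyldimethylsilyl)oxy]methyl}octa-1,5,7-trien-4-one | C=C/C=C(/CO[Si](C)(C)C(C)(C)C)\C(=O)[C@@H](O[Si](C)(C)C(C)(C)C)C=C
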